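How much target stands in the flask at 3.0 min, and how much of the substrate has reacted?

| flask | substrate | reagent in the second phase | remark | time | volume of the second phase over the first |
|---|---|---|---|---|---|
| midnight | 0.025 M | 0.035 M | run made earlier |  |  |
| autumn | 0.038 M | 0.035 M | run made earlier |  |  |
| flask | 0.050 M | 0.0350 M |  | 3.0 min | 2.0 |

| run | time / min | target / % | substrate / % |
|---|---|---|---|
| midnight | 0.200 | 9.6 | 83.1 |
| midnight | 0.500 | 24.8 | 58.7 |
| midnight | 1.00 | 35.7 | 34.7 |
| midnight | 1.50 | 38.5 | 22.2 |
| midnight | 2.00 | 38.9 | 17.6 |
| midnight | 3.00 | 37.1 | 12.1 |
| midnight | 4.00 | 35.0 | 10.1 |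
| autumn | 0.500 | 22.3 | 60.2 |
| autumn | 1.00 | 31.4 | 39.0 |
| autumn | 1.50 | 32.3 | 27.9 |
| autumn | 2.00 | 33.2 | 21.8 |
| autumn | 2.50 | 33.5 | 19.0 |
| autumn | 3.00 | 32.5 | 15.8 |
| autumn | 4.00 | 30.9 | 13.1 |

(standard deviation of a reading: 0.5 percentage points)

- percent here means substrate units held: one side product counts as two
- in the second phase: reagent in the second phase; everything else is in the first
- charges count per volume of the first phase; a concentration in a rate is the amount of a species over the volume of its own phase; every rate counts per litre of the first phase
- on the list of suspects stand: 2 reagent in the reaction phase -> homo dimer; substrate <-> dormant form; reagent in the reaction phase <-> reagent in the second phase; substrate + target -> side product; substrate + reagent in the reaction phase -> target; reagent in the reaction phase + target -> over-reacted product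
- the earlier runs hold the two phases in the same ratio of volumes as the flask asked about
- what has gone from substrate into another species counts as reacted, even if it can come back

- amount of target at 3.0 min, in percent of the substrate charged
- part of the substrate charged that has reacted at 3.0 min

I read both earlier runs at 3.00 min, the time asked of the flask, and divide the target held by the reagent in the second phase charged. Midnight gives 0.265 and autumn 0.353; this is the reagent yield. In the flask the reagent in the second phase is the limiting reagent, with less charged than substrate, so a reagent yield of one would mean 70.0 % of target, a ceiling.

Two simple versions can be reckoned in the head. If the yield stays at autumn's value, the flask holds 24.7 %. If it keeps rising in a straight line with the substrate charge, the flask holds 30.4 %. The yield is larger in autumn than at midnight, so I don't take the lower version. Two runs give a line but can show no bend, so I distrust the straight line too. My own reckoning is the middle, 27.5 %.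

The forecast says 29.3 % of target, more than my 27.5 %, and 81 % reacted, and adds: “This is an extrapolation, not a fitted model”.

The flask gives 26.6 % of target and 80.0 % reacted, so the forecast holds on both.

    2 reagent in the reaction phase → homo dimer (k = 0.430 L mol⁻¹ s⁻¹)
    substrate ⇌ dormant form (K = 0.550, k = 0.00620 s⁻¹)
    reagent in the reaction phase ⇌ reagent in the second phase, rate k3*([reagent in the reaction phase] - [reagent in the second phase]/K3) per volume of the first phase (partition coefficient = 1.70, kL = 0.0980 s⁻¹)
    substrate + target → side product (k = 0.200 L mol⁻¹ s⁻¹)
    substrate + reagent in the reaction phase → target (k = 3.30 L mol⁻¹ s⁻¹)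
    reagent in the reaction phase + target → over-reacted product (k = 1.30 L mol⁻¹ s⁻¹)

The flask's reagent yield is 0.380, higher than autumn's 0.353. The neighbouring flask is the same one with 0.12 M of substrate. Its ceiling is 29.2 %, and autumn's yield would give it 10.3 %. It holds 6.61 % of target, a reagent yield of 0.227, lower than midnight's 0.265, with 37.2 % as side product and 34.1 % as substrate.

The runs were computed on assumed constants; scatter was added.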